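The target of this flask comes from substrate, mostly through the step that carries acid, and the questions are how far that has gone and what the pH is at the end.

    substrate + acid → weak acid + acid + target (k1 = 21.1 /M/min)
    substrate → weak acid + target (k2 = 5.29 × 10⁻⁴ /min)
    weak acid → by-product carried off (k3 = 1.77 /min)
    weak acid ⇌ conjugate base + acid, settled at all times (K4 = 7.9 × 10⁻⁷ M)
    substrate → decomposition product (k5 = 3.23 × 10⁻⁴ /min)

substrate 0.087 M; acid 8.70 mM; time 15 min

- part of the substrate that has reacted at 15 min
- pH of the solution at 15 min

- acid is the free proton; pH is minus the decimal logarithm of its molar concentration
- run time (flask): 15 min

Two chemists dispute this flask. The first says that acid stands on both sides of its step, so it is a catalyst, c(acid) stays at its charge of 8.70 mM, and substrate decays pseudo-first-order. The second says that each substrate leaves a weak acid that gives up protons of its own, so c(acid) should climb, the pH sink and the decay quicken.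

I test the second view at its strongest by letting the whole 0.087 M of substrate stand as weak acid. The balance then adds K4 times c(weak acid) over c(acid), which is 0.00790 mM of acid, far less than the charge. The second view has its region where the charged acid is small against 0.262 mM, the acid that 0.087 M of weak acid gives by itself in the balance, and this flask stands well above that.

So I reckon with the first view, in logarithms. A first-order fall is a straight line in the logarithm, and it can be counted in decades, each a fall by a factor of 10. The substrate's rate constant is k1 times c(acid) plus the two acid-free steps, 0.184 /min, and that pair is much the smaller part. The decade time, 2.3 over this constant, is 12.5 min. The run of 15 min is then 1.20 decades, which leaves 6.29 % of the substrate, so 93.7 % has reacted, and the pH stays that of the charge.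

The forecast, holding that “the weak acid barely dissociates at this pH”, gives 93.7 % reacted and pH 2.06.

The flask gives 93.7 % reacted and pH 2.06, with acid at 100 % of its charge, so the first chemist stands. In this flask the acid-carried step ran at unchanged c(acid), and substrate stood at 25.1 % at 7.50 min, which is 0.600 decades of 12.5 min, and at 6.29 % at 15.0 min. Behind it, weak acid, with a half-life of 0.39 min by its step to by-product, went from 0.00695 M at 1.50 min to 6.35 × 10⁻⁴ M at 15.0 min, while by-product reached 0.0808 M. The neighbour flask with 0.0052 M of acid has a decade time of 20.8 min, so its 15 min are 0.721 decades, a fall to 19.0 %, and that flask held 19 % of its substrate.

The constants used here stand for no real mixture; what happens was integrated by code.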